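## Retrosynthetic overview

1. The target 20 comes from pentamethyl ether 19 by ether cleavage, and 19 from tribromide 17 (3 × Br → CHO). Every formyl carbon is carried as an aryl bromide placed before the two halves are joined, so no late electrophilic substitution has to tell C6 from C8.
2. The C4–H centre of 17 comes from tertiary benzylic alcohol 16 by ionic hydrogenation, with hydride delivered anti to the C3 isopropyl group.
3. Key disconnection: 16 comes from aldol 7 and aryne 15, forming O1–C8a and C4a–C4 in one operation. This closes the dihydropyran ring, the only ring made in the route; both benzene rings are bought.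
4. Enabling feature: in the A ring the C4a–C8a bond lies between the oxygen-bearing C5 and the unsubstituted C8–H, so an aryne on this bond is polarised by the C5 methoxy group (oxygen adds at C8a, carbanion forms at C4a). O1 and C4 stand 1,3 across C2–C3 (an aldol pattern), so O-arylation is followed by a six-membered ring closure onto a C4 ketone.
5. Aldol 7 comes from an Evans anti-aldol of imide 3 with aldehyde 2 (sets C2 and C3), then Weinreb amide and isobutyl Grignard. Aryne precursor 14 comes from 2-bromo-1,3-dimethoxybenzene 8.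

Key step: step 8

Remark 1: imide 3 is treated as purchasable (a catalogue item in both enantiomeric forms); otherwise it is one N-acylation from (R)-4-benzyloxazolidin-2-one.

Remark 2: the C4 carbinol configuration of 16 is left uncontrolled on purpose, because step 9 passes through a planar C4 cation; 16 is drawn without a descriptor at C4.

## Route

Step 1
Reactants: 1 2,4,6-trimethoxybenzaldehyde
Product: 2 3,5-dibromo-2,4,6-trimethoxybenzaldehyde
Conditions: Br2 (2.1 equiv), NaOAc, AcOH, rt
Reagents that add atoms: bromine, BrBr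
Why: Electrophilic aromatic bromination at the only two ring C–H positions, each activated by two ortho and one para methoxy group; no stereocenter is formed.

Step 2
Reactants: 3 (R)-4-benzyl-3-(3-methylbutanoyl)oxazolidin-2-one; 2 3,5-dibromo-2,4,6-trimethoxybenzaldehyde
Product: 5 (R)-4-benzyl-3-[(2S,3R)-3-(3,5-dibromo-2,4,6-trimethoxyphenyl)-3-hydroxy-2-isopropylpropanoyl]oxazolidin-2-one, via O-trimethylsilyl aldol imide 4 (not isolated)
Conditions: MgCl2 (0.2 equiv), Et3N, TMSCl, EtOAc, rt; then TFA (cat.), MeOH
Reagents that add atoms: none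
Why: Evans magnesium halide-catalysed anti-aldol of an N-acyloxazolidinone with a non-enolisable aromatic aldehyde, in which the chelated (Z)-magnesium enolate is attacked on the face opposite the benzyl group through a boat-like transition state, setting the α-carbon (S) and the carbinol carbon (R) in the anti relationship (future C3 and C2 of the chroman), with silylation driving the equilibrium.

Step 3
Reactants: 5 (R)-4-benzyl-3-[(2S,3R)-3-(3,5-dibromo-2,4,6-trimethoxyphenyl)-3-hydroxy-2-isopropylpropanoyl]oxazolidin-2-one
Product: 6 (2S,3R)-3-(3,5-dibromo-2,4,6-trimethoxyphenyl)-3-hydroxy-N-methoxy-N-methyl-2-isopropylpropanamide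
Conditions: MeNH(OMe)·HCl, AlMe3, CH2Cl2, −20 °C to rt; aq. HCl work-up
Reagents that add atoms: N,O-dimethylhydroxylamine hydrochloride, CNOC.Cl
Why: Aluminium amide transamination of a β-hydroxy imide (Weinreb amide formation), assisted by the free hydroxyl as its aluminium alkoxide, which should leave both stereocenters untouched.

Step 4
Reactants: 6 (2S,3R)-3-(3,5-dibromo-2,4,6-trimethoxyphenyl)-3-hydroxy-N-methoxy-N-methyl-2-isopropylpropanamide
Product: 7 (1R,2S)-1-(3,5-dibromo-2,4,6-trimethoxyphenyl)-1-hydroxy-5-methyl-2-isopropylhexan-3-one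
Conditions: i-BuMgBr (4 equiv), THF, −20 to 0 °C; aq. NH4Cl
Reagents that add atoms: isobutylmagnesium bromide, CC(C)C[Mg]Br
Why: Weinreb ketone synthesis, in which the chelated tetrahedral magnesium adduct prevents over-addition and keeps the α-stereocenter from enolising until work-up.

Step 5
Reactants: 8 2-bromo-1,3-dimethoxybenzene
Product: 10 4-bromo-3,5-dimethoxyphenol, via aryl pinacol boronate 9 (not isolated)
Conditions: [Ir(OMe)(cod)]2 (1.5 mol%), dtbpy (3 mol%), B2pin2, THF, 80 °C; then Oxone, acetone/H2O, rt
Reagents that add atoms: potassium peroxymonosulfate (Oxone), [K+].[O-]S(=O)(=O)OO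
Why: Sterically controlled iridium-catalysed C–H borylation at the only C–H without an ortho substituent (C5), followed by oxidation of the C–B bond to the phenol.

Step 6
Reactants: 10 4-bromo-3,5-dimethoxyphenol
Product: 11 4-bromo-2-iodo-3,5-dimethoxyphenol
Conditions: NIS (1.0 equiv), MeCN, 0 °C
Reagents that add atoms: N-iodosuccinimide, O=C1CCC(=O)N1I
Why: Electrophilic iodination ortho to the phenol; the two open ring positions are equivalent, so only mono- versus di-iodination has to be controlled by stoichiometry.

Step 7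
Reactants: 11 4-bromo-2-iodo-3,5-dimethoxyphenol
Product: 14 4-bromo-3,5-dimethoxy-2-(trimethylsilyl)phenyl trifluoromethanesulfonate, via aryl trimethylsilyl ether 12 (not isolated), via lithium 2-silylphenoxide 13 (not isolated)
Conditions: HMDS, THF, 70 °C, concentrate; n-BuLi (1.0 equiv), THF, −100 °C; Tf2O, −100 °C to rt
Reagents that add atoms: hexamethyldisilazane, C[Si](C)(C)N[Si](C)(C)C; trifluoromethanesulfonic anhydride, O=S(=O)(OS(=O)(=O)C(F)(F)F)C(F)(F)F
Why: Standard o-silylaryl triflate (Kobayashi precursor) synthesis: O-silylation, iodine–lithium exchange (far faster than exchange of the bromide at −100 °C), retro-Brook 1,3-O-to-C silyl shift and triflation of the resulting phenoxide.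

Step 8
Reactants: 7 (1R,2S)-1-(3,5-dibromo-2,4,6-trimethoxyphenyl)-1-hydroxy-5-methyl-2-isopropylhexan-3-one; 14 4-bromo-3,5-dimethoxy-2-(trimethylsilyl)phenyl trifluoromethanesulfonate
Product: 16 (2R,3S)-6-bromo-2-(3,5-dibromo-2,4,6-trimethoxyphenyl)-4-isobutyl-3-isopropyl-5,7-dimethoxychroman-4-ol (C4 epimers not distinguished), via 4-bromo-3,5-dimethoxybenzyne 15 (not isolated)
Conditions: CsF (3 equiv), MeCN/toluene, rt; 14 (1.3 equiv) added slowly
Reagents that add atoms: none
Why: Proposed new method: fluoride-triggered 1,2-elimination of 14 releases aryne 15, the fluoride-activated carbinol oxygen of 7 adds to the aryne carbon remote from the flanking methoxy group (future C8a), and the aryl anion formed at the methoxy-flanked carbon (future C4a) adds to the ketone carbon lying 1,3 to that oxygen, so O1–C8a and C4a–C4 form in one operation. The closest known reaction type is the aryne annulation of o-hydroxyaryl ketones, aldehydes and esters to xanthenols and xanthones (O-arylation, then carbonyl capture by the aryl anion); what is new is its use on an aliphatic aldol adduct. The dihydropyran ring closes in the second event by 6-exo-trig addition of the aryl anion to the C=O group. C2 and C3 are carried over unchanged from 7 (the C2–O bond is not broken and caesium fluoride is too weak a base to enolise C3), and the new C4 carbinol centre needs no control because step 9 planarises it. The step needs regioselective aryne addition, secured by the polarisation of the aryne by its ortho methoxy group while the other terminus sits next to an unsubstituted C–H, and carbonyl capture faster than protonation of the aryl anion or retro-aldol cleavage, secured by the six-membered geometry, the aprotic medium and slow release of the aryne.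

Step 9
Reactants: 16 (2R,3S)-6-bromo-2-(3,5-dibromo-2,4,6-trimethoxyphenyl)-4-isobutyl-3-isopropyl-5,7-dimethoxychroman-4-ol
Product: 17 (2R,3R,4S)-6-bromo-2-(3,5-dibromo-2,4,6-trimethoxyphenyl)-4-isobutyl-3-isopropyl-5,7-dimethoxychroman
Conditions: Et3SiH (5 equiv), TFA (5 equiv), CH2Cl2, −40 to 0 °C
Reagents that add atoms: none
Why: Ionic hydrogenation, in which acid ionises the tertiary benzylic alcohol to a C4 cation stabilised by O1 and the 5- and 7-methoxy groups and triethylsilane delivers hydride to the face opposite the adjacent C3 isopropyl group, setting C4 (S) with the isobutyl group cis to isopropyl and pseudo-axial, away from the peri 5-methoxy group (also the more stable C4 epimer).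

Step 10
Reactants: 17 (2R,3R,4S)-6-bromo-2-(3,5-dibromo-2,4,6-trimethoxyphenyl)-4-isobutyl-3-isopropyl-5,7-dimethoxychroman
Product: 19 5-[(2R,3R,4S)-6-formyl-4-isobutyl-3-isopropyl-5,7-dimethoxychroman-2-yl]-2,4,6-trimethoxybenzene-1,3-dicarbaldehyde, via trilithio derivative 18 (not isolated)
Conditions: t-BuLi (6.6 equiv), THF, −78 °C; DMF, −78 to 0 °C; aq. NH4Cl
Reagents that add atoms: N,N-dimethylformamide, CN(C)C=O
Why: Threefold bromine–lithium exchange (each bromide lies between two methoxy groups, which speed the exchange and stabilise the aryllithium) followed by formylation with DMF; exchange at −78 °C should outpace benzylic deprotonation, so no stereocenter is touched.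

Step 11
Reactants: 19 5-[(2R,3R,4S)-6-formyl-4-isobutyl-3-isopropyl-5,7-dimethoxychroman-2-yl]-2,4,6-trimethoxybenzene-1,3-dicarbaldehyde
Product: 20 5-[(2R,3R,4S)-6-formyl-5,7-dihydroxy-4-isobutyl-3-isopropylchroman-2-yl]-2,4,6-trihydroxybenzene-1,3-dicarbaldehyde (CNP0328914.1)
Conditions: BBr3 (12 equiv), CH2Cl2, −78 to 0 °C; H2O
Reagents that add atoms: none
Why: Boron tribromide cleavage of five aryl methyl ethers, each ortho to a formyl group that anchors the boron; the electron-poor aryl groups disfavour ionisation of the C2–O1 bond, so the three stereocenters should be retained.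

## Compound list

1 | 2,4,6-trimethoxybenzaldehyde | COc1cc(OC)c(C=O)c(OC)c1 | starting material
2 | 3,5-dibromo-2,4,6-trimethoxybenzaldehyde | COc1c(Br)c(OC)c(C=O)c(OC)c1Br | intermediate
3 | (R)-4-benzyl-3-(3-methylbutanoyl)oxazolidin-2-one | CC(C)CC(=O)N1[C@H](Cc2ccccc2)COC1=O | starting material
4 | (R)-4-benzyl-3-[(2S,3R)-3-(3,5-dibromo-2,4,6-trimethoxyphenyl)-2-isopropyl-3-(trimethylsilyloxy)propanoyl]oxazolidin-2-one | COc1c(Br)c(OC)c([C@H](O[Si](C)(C)C)[C@@H](C(=O)N2[C@H](Cc3ccccc3)COC2=O)C(C)C)c(OC)c1Br | intermediate
5 | (R)-4-benzyl-3-[(2S,3R)-3-(3,5-dibromo-2,4,6-trimethoxyphenyl)-3-hydroxy-2-isopropylpropanoyl]oxazolidin-2-one | COc1c(Br)c(OC)c([C@H](O)[C@@H](C(=O)N2[C@H](Cc3ccccc3)COC2=O)C(C)C)c(OC)c1Br | intermediate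
6 | (2S,3R)-3-(3,5-dibromo-2,4,6-trimethoxyphenyl)-3-hydroxy-N-methoxy-N-methyl-2-isopropylpropanamide | COc1c(Br)c(OC)c([C@H](O)[C@@H](C(=O)N(C)OC)C(C)C)c(OC)c1Br | intermediate
7 | (1R,2S)-1-(3,5-dibromo-2,4,6-trimethoxyphenyl)-1-hydroxy-5-methyl-2-isopropylhexan-3-one | COc1c(Br)c(OC)c([C@H](O)[C@@H](C(=O)CC(C)C)C(C)C)c(OC)c1Br | intermediate
8 | 2-bromo-1,3-dimethoxybenzene | COc1cccc(OC)c1Br | starting material
9 | 2-(4-bromo-3,5-dimethoxyphenyl)-4,4,5,5-tetramethyl-1,3,2-dioxaborolane | COc1cc(B2OC(C)(C)C(C)(C)O2)cc(OC)c1Br | intermediate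
10 | 4-bromo-3,5-dimethoxyphenol | COc1cc(O)cc(OC)c1Br | intermediate
11 | 4-bromo-2-iodo-3,5-dimethoxyphenol | COc1cc(O)c(I)c(OC)c1Br | intermediate
12 | (4-bromo-2-iodo-3,5-dimethoxyphenoxy)trimethylsilane | COc1cc(O[Si](C)(C)C)c(I)c(OC)c1Br | intermediate
13 | lithium 4-bromo-3,5-dimethoxy-2-(trimethylsilyl)phenoxide | COc1cc([O-])c([Si](C)(C)C)c(OC)c1Br.[Li+] | intermediate
14 | 4-bromo-3,5-dimethoxy-2-(trimethylsilyl)phenyl trifluoromethanesulfonate | COc1cc(OS(=O)(=O)C(F)(F)F)c([Si](C)(C)C)c(OC)c1Br | intermediate
15 | 4-bromo-3,5-dimethoxybenzyne (4-bromo-3,5-dimethoxy-1,2-didehydrobenzene) | COC1=C(Br)C(OC)=CC#C1 | intermediate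
16 | (2R,3S)-6-bromo-2-(3,5-dibromo-2,4,6-trimethoxyphenyl)-4-isobutyl-3-isopropyl-5,7-dimethoxychroman-4-ol (C4 not defined) | CC(C)CC1(O)c2c(cc(OC)c(Br)c2OC)O[C@@H](c2c(OC)c(Br)c(OC)c(Br)c2OC)[C@@H]1C(C)C | intermediate
17 | (2R,3R,4S)-6-bromo-2-(3,5-dibromo-2,4,6-trimethoxyphenyl)-4-isobutyl-3-isopropyl-5,7-dimethoxychroman | CC(C)C[C@@H]1c2c(cc(OC)c(Br)c2OC)O[C@@H](c2c(OC)c(Br)c(OC)c(Br)c2OC)[C@@H]1C(C)C | intermediate
18 | trilithio derivative of 17 (lithium in place of each of the three bromine atoms) | CC(C)C[C@@H]1c2c(cc(OC)c([Li])c2OC)O[C@@H](c2c(OC)c([Li])c(OC)c([Li])c2OC)[C@@H]1C(C)C | intermediate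
19 | 5-[(2R,3R,4S)-6-formyl-4-isobutyl-3-isopropyl-5,7-dimethoxychroman-2-yl]-2,4,6-trimethoxybenzene-1,3-dicarbaldehyde | CC(C)C[C@@H]1c2c(cc(OC)c(C=O)c2OC)O[C@@H](c2c(OC)c(C=O)c(OC)c(C=O)c2OC)[C@@H]1C(C)C | intermediate
20 | 5-[(2R,3R,4S)-6-formyl-5,7-dihydroxy-4-isobutyl-3-isopropylchroman-2-yl]-2,4,6-trihydroxybenzene-1,3-dicarbaldehyde (CNP0328914.1) | CC(C)C[C@@H]1c2c(cc(O)c(C=O)c2O)O[C@@H](c2c(O)c(C=O)c(O)c(C=O)c2O)[C@@H]1C(C)C | target

## Step count and risks

Total step count: 11. Longest linear sequence: 8 steps (steps 1, 2, 3, 4, 8, 9, 10, 11).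

**Step 8 (Proposed new method).** The aryl anion may be protonated before it reaches the ketone (plain O–H insertion), the hindered hydroxyl may add too slowly to the aryne, or 7 may undergo retro-aldol cleavage under fluoride.

The fallback builds the same two bonds one after the other with known reactions. It sets out from Weinreb amide 6 and from boronate 9 (isolated in this case) and comes back at 16.
- Copper-mediated fluorination of the aryl boronate 9 should give 2-bromo-5-fluoro-1,3-dimethoxybenzene F1.
- LDA (THF, −78 °C) lithiates F1 at the only open position, between fluorine and methoxy. The aryllithium is added to the magnesium alkoxide of 6 (Weinreb ketone synthesis) to give (2S,3R)-1-(3-bromo-6-fluoro-2,4-dimethoxyphenyl)-3-(3,5-dibromo-2,4,6-trimethoxyphenyl)-3-hydroxy-2-isopropylpropan-1-one F2.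
- K2CO3 in DMF should close the ring by intramolecular nucleophilic aromatic substitution of the fluoride activated by the ortho acyl group, giving (2R,3S)-6-bromo-2-(3,5-dibromo-2,4,6-trimethoxyphenyl)-3-isopropyl-5,7-dimethoxychroman-4-one F3.
- The isobutylcerium reagent (i-BuMgBr, CeCl3, THF, −78 °C) adds to the ketone to give 16.

**Step 9.** The C4 cation may lose the C3 proton (E1), which would erode the C3 configuration, or hydride may be delivered to the wrong face.

The fallback replaces the cation by a radical. It sets out from 16 and comes back at 17 with no new isolated compound. Titanocene(III) chloride (Cp2TiCl2, Mn, THF, reflux, with 1,4-cyclohexadiene as hydrogen donor) should cleave the benzylic C–O bond homolytically through the titanium(III) alkoxide. The C4 radical, or its organotitanium form, is then quenched from the face opposite the isopropyl group, and aryl bromides are not reduced by this reagent.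

**Step 2.** Soft enolisation of the β-branched imide may be slow, and addition to the di-ortho-substituted aldehyde may be slow and reversible, giving low conversion or eroded anti selectivity.

The fallback drops the auxiliary and maps the whole C3–C4 side chain onto a symmetric bulk ketone. It sets out from aldehyde 2 and comes back at 7, so steps 3 and 4 are not needed.
- Commercial 2,6-dimethylheptan-4-one is enolised with dicyclohexylboron chloride and Et3N (Et2O, 0 °C) to (E)-[(2,6-dimethylhept-3-en-4-yl)oxy]dicyclohexylborane F4.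
- F4 adds to 2 at −78 °C through a chair transition state to give the anti-aldol as a racemate after oxidative work-up (H2O2, pH 7 buffer).
- Preparative chromatography on a chiral stationary phase should deliver 7 and set aside its enantiomer (1S,2R)-1-(3,5-dibromo-2,4,6-trimethoxyphenyl)-1-hydroxy-5-methyl-2-isopropylhexan-3-one F5.

Further compounds
F1 | step 8 | 2-bromo-5-fluoro-1,3-dimethoxybenzene | COc1cc(F)cc(OC)c1Br
F2 | step 8 | (2S,3R)-1-(3-bromo-6-fluoro-2,4-dimethoxyphenyl)-3-(3,5-dibromo-2,4,6-trimethoxyphenyl)-3-hydroxy-2-isopropylpropan-1-one | COc1c(Br)c(OC)c([C@H](O)[C@@H](C(=O)c2c(F)cc(OC)c(Br)c2OC)C(C)C)c(OC)c1Br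
F3 | step 8 | (2R,3S)-6-bromo-2-(3,5-dibromo-2,4,6-trimethoxyphenyl)-3-isopropyl-5,7-dimethoxychroman-4-one | O=C1c2c(cc(OC)c(Br)c2OC)O[C@@H](c2c(OC)c(Br)c(OC)c(Br)c2OC)[C@@H]1C(C)C
F0 | step 9 | none | none
F4 | step 2 | (E)-[(2,6-dimethylhept-3-en-4-yl)oxy]dicyclohexylborane | CC(C)C/C(OB(C1CCCCC1)C1CCCCC1)=C\C(C)C
F5 | step 2 | (1S,2R)-1-(3,5-dibromo-2,4,6-trimethoxyphenyl)-1-hydroxy-5-methyl-2-isopropylhexan-3-one | COc1c(Br)c(OC)c([C@@H](O)[C@H](C(=O)CC(C)C)C(C)C)c(OC)c1Br
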